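**Plan**
1. Marchantin H is an achiral 18-membered ring built from arenes A (4-hydroxy-3-aryloxybenzyl), B (para-phenylene), C (2-aryloxy-3,4-dihydroxyphenyl) and D (meta-phenylene), two diaryl ether oxygens (A–O–B, C–O–D) and two CH2–CH2 bridges (B–C, D–A).
2. Retrosynthetic cuts, in order: the three O–CH3 bonds of a trimethyl ether; the D–CH2–CH2–A bond, traced back to a CH2–NH–CH2 unit (deletion of the one ring nitrogen of a 19-membered azacycle); the N–CH2(ring D) bond (reductive amination); the B–C bridge (Wittig, then hydrogenation); the two aryl C–O bonds (SNAr for A–O–B, Ullmann for C–O–D).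
3. Enabling feature: both carbons of the D–CH2–CH2–A bond are benzylic methylenes (one on ring D, one on ring A para to the ring A oxygen). A secondary bis-benzylic amine can therefore lose its nitrogen as N2 through an isodiazene, and the resulting benzylic radical pair is held in one molecule by the B–C bridge and both ether links.
4. Forward: A–O–B ether, then ring B phosphonium salt; C–O–D ether; Wittig joins B to C; one hydrogenation saturates the bridge and turns the ring A nitrile into CH2NH2; unmasking the ring D aldehyde closes the 19-membered aza ring; nitrogen deletion contracts it to the 18-membered carbocycle; BBr3 frees the three phenols.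
5. Stereochemistry: the target has no stereocentre; alkene and imine geometries are erased by reduction.

Key step: step 9

Assumption: marchantin H is taken as conformationally mobile, without configurationally stable atropisomers, so no element of chirality has to be controlled.

**Route**

Step 1
Reactants: 1 3-hydroxy-4-methoxybenzonitrile; 2 4-fluorobenzaldehyde
Product: 3 3-(4-formylphenoxy)-4-methoxybenzonitrile
Conditions: K2CO3, DMAc, 140 °C
Reagents that add atoms: none
Why: Nucleophilic aromatic substitution (SNAr): the phenoxide of 1 displaces fluoride from 2, which is activated by its para-formyl group, and the nitrile is inert to carbonate.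

Step 2
Reactants: 3 3-(4-formylphenoxy)-4-methoxybenzonitrile
Product: 4 3-[4-(hydroxymethyl)phenoxy]-4-methoxybenzonitrile
Conditions: NaBH4, MeOH/THF, 0 °C
Reagents that add atoms: none
Why: Chemoselective hydride reduction: NaBH4 should reduce the aldehyde to the benzylic alcohol and leave the aryl nitrile and the diaryl ether untouched.

Step 3
Reactants: 4 3-[4-(hydroxymethyl)phenoxy]-4-methoxybenzonitrile
Product: 5 [4-(5-cyano-2-methoxyphenoxy)benzyl]triphenylphosphonium bromide
Conditions: PPh3·HBr, MeCN, reflux
Reagents that add atoms: triphenylphosphine hydrobromide, [Br-].c1ccc(cc1)[PH+](c1ccccc1)c1ccccc1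
Why: Acid-promoted substitution of an electron-rich (para-aryloxy) benzylic alcohol by triphenylphosphine hydrobromide should give the benzylic phosphonium salt directly, and the nitrile does not take part.

Step 4
Reactants: 6 3-hydroxybenzaldehyde
Product: 7 3-(1,3-dioxolan-2-yl)phenol
Conditions: ethylene glycol, pTsOH (cat.), toluene, reflux, Dean–Stark trap
Reagents that add atoms: ethylene glycol, OCCO
Why: Acid-catalysed acetalisation with azeotropic removal of water masks the ring D aldehyde as a base-stable 1,3-dioxolane and leaves the phenol free.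

Step 5
Reactants: 7 3-(1,3-dioxolan-2-yl)phenol; 8 2-bromo-3,4-dimethoxybenzaldehyde
Product: 9 2-[3-(1,3-dioxolan-2-yl)phenoxy]-3,4-dimethoxybenzaldehyde
Conditions: CuI (10 mol %), N,N-dimethylglycine hydrochloride (30 mol %), Cs2CO3, dioxane, 100 °C
Reagents that add atoms: none
Why: Ullmann diaryl ether synthesis (copper-catalysed C–O coupling): the ortho-formyl group activates the C–Br bond and offsets the hindrance of the flanking methoxy group, and both aldehyde and acetal tolerate carbonate.

Step 6
Reactants: 5 [4-(5-cyano-2-methoxyphenoxy)benzyl]triphenylphosphonium bromide; 9 2-[3-(1,3-dioxolan-2-yl)phenoxy]-3,4-dimethoxybenzaldehyde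
Product: 11 3-[4-(2-{2-[3-(1,3-dioxolan-2-yl)phenoxy]-3,4-dimethoxyphenyl}ethenyl)phenoxy]-4-methoxybenzonitrile (E/Z mixture), via phosphonium ylide 10 (not isolated)
Conditions: K2CO3, 18-crown-6 (cat.), CH2Cl2, reflux
Reagents that add atoms: none
Why: Wittig olefination of a semi-stabilised benzylic ylide with an aryl aldehyde; an E/Z mixture is expected and is of no consequence because the double bond is saturated in step 7, and nitrile and acetal are stable to the mild base.

Step 7
Reactants: 11 3-[4-(2-{2-[3-(1,3-dioxolan-2-yl)phenoxy]-3,4-dimethoxyphenyl}ethenyl)phenoxy]-4-methoxybenzonitrile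
Product: 12 {3-[4-(2-{2-[3-(1,3-dioxolan-2-yl)phenoxy]-3,4-dimethoxyphenyl}ethyl)phenoxy]-4-methoxyphenyl}methanamine
Conditions: H2 (4 bar), Raney Ni, 7 M NH3 in MeOH/THF, rt
Reagents that add atoms: none
Why: Heterogeneous hydrogenation over Raney Ni should saturate the stilbene C=C and reduce the aryl nitrile to the primary benzylic amine; ammonia suppresses secondary-amine formation by intercepting the intermediate aldimine, and the dioxolane is stable under these basic conditions.

Step 8
Reactants: 12 {3-[4-(2-{2-[3-(1,3-dioxolan-2-yl)phenoxy]-3,4-dimethoxyphenyl}ethyl)phenoxy]-4-methoxyphenyl}methanamine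
Product: 15 aza-macrocycle (19-membered secondary amine ring D–CH2–NH–CH2–ring A; tri-O-methyl), via amino aldehyde hydrochloride 13 (not isolated), via macrocyclic aldimine 14 (not isolated)
Conditions: 1 M aq HCl, THF, rt; evaporate; then MeOH (about 1 mM), Et3N, rt; then NaBH4, 0 °C
Reagents that add atoms: none
Why: Acetal hydrolysis unmasks the ring D aldehyde while the amine is held as its ammonium salt; on neutralisation at high dilution, reversible imine condensation should favour the unstrained 19-membered cyclic aldimine over oligomers, and NaBH4 then fixes it as the secondary amine (intramolecular reductive amination).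

Step 9
Reactants: 15 aza-macrocycle (19-membered secondary amine ring D–CH2–NH–CH2–ring A; tri-O-methyl)
Product: 18 marchantin H tri-O-methyl ether, via N-amino adduct 16 (not isolated), via isodiazene 17 (not isolated)
Conditions: N-(benzyloxy)-N-(pivaloyloxy)-4-(trifluoromethyl)benzamide (1.5 equiv), THF (0.02 M), 45 °C
Reagents that add atoms: none
Why: Nitrogen deletion of a secondary amine with an anomeric amide: the ring nitrogen of 15 attacks the amide nitrogen and displaces pivalate to give adduct 16, which undergoes reductive elimination (benzyloxy shift to the acyl carbon) to benzyl 4-(trifluoromethyl)benzoate and isodiazene 17; loss of N2 leaves a benzylic radical pair that recombines to the CH2–CH2 bond. The closest known reaction type is the anomeric-amide nitrogen deletion of acyclic dibenzylic secondary amines to bibenzyls and of benzo-fused cyclic amines to ring-contracted carbocycles. The 18-membered ring arises by contraction of the 19-membered azacycle, the closing event being intramolecular radical–radical recombination of a tethered 1,18-diradical, so no exo/endo descriptor of a polar cyclisation applies. No stereocentre is formed. The step needs C–C recombination to outrun the 1,2-hydrogen shift of the isodiazene to a hydrazone and intermolecular radical coupling; both carbons are benzylic (ring A CH2 para to the methoxy group, ring D CH2), which should make N2 loss fast and the radicals unreactive towards THF, while the B–C ethano bridge and the two ether oxygens keep the pair within one molecule, helped by moderate dilution. The phenols are masked as methyl ethers, so the secondary amine is the only nucleophile that the electrophilic amide nitrogen meets.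

Step 10
Reactants: 18 marchantin H tri-O-methyl ether
Product: 19 marchantin H
Conditions: BBr3 (9 equiv), CH2Cl2, −78 °C to rt; then H2O
Reagents that add atoms: none
Why: Lewis-acid cleavage of aryl methyl ethers (BBr3 demethylation): bromide attacks the methyl carbon of each borane-complexed ether, while the diaryl ether C–O bonds, which offer no sp3 carbon, should stay intact; work-up hydrolyses the aryl borates.

**Compound list**
1 | 3-hydroxy-4-methoxybenzonitrile | N#Cc1ccc(OC)c(O)c1 | starting material
2 | 4-fluorobenzaldehyde | O=Cc1ccc(F)cc1 | starting material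
3 | 3-(4-formylphenoxy)-4-methoxybenzonitrile | N#Cc1ccc(OC)c(Oc2ccc(C=O)cc2)c1 | intermediate
4 | 3-[4-(hydroxymethyl)phenoxy]-4-methoxybenzonitrile | N#Cc1ccc(OC)c(Oc2ccc(CO)cc2)c1 | intermediate
5 | [4-(5-cyano-2-methoxyphenoxy)benzyl]triphenylphosphonium bromide | N#Cc1ccc(OC)c(Oc2ccc(C[P+](c3ccccc3)(c3ccccc3)c3ccccc3)cc2)c1.[Br-] | intermediate
6 | 3-hydroxybenzaldehyde | O=Cc1cccc(O)c1 | starting material
7 | 3-(1,3-dioxolan-2-yl)phenol | Oc1cccc(c1)C1OCCO1 | intermediate
8 | 2-bromo-3,4-dimethoxybenzaldehyde | O=Cc1ccc(OC)c(OC)c1Br | starting material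
9 | 2-[3-(1,3-dioxolan-2-yl)phenoxy]-3,4-dimethoxybenzaldehyde | O=Cc1ccc(OC)c(OC)c1Oc1cccc(c1)C1OCCO1 | intermediate
10 | [4-(5-cyano-2-methoxyphenoxy)benzylidene]triphenylphosphorane (ylide, not isolated) | N#Cc1ccc(OC)c(Oc2ccc(C=P(c3ccccc3)(c3ccccc3)c3ccccc3)cc2)c1 | intermediate
11 | 3-[4-(2-{2-[3-(1,3-dioxolan-2-yl)phenoxy]-3,4-dimethoxyphenyl}ethenyl)phenoxy]-4-methoxybenzonitrile (E/Z mixture, geometry left open) | N#Cc1ccc(OC)c(Oc2ccc(C=Cc3ccc(OC)c(OC)c3Oc3cccc(c3)C3OCCO3)cc2)c1 | intermediate
12 | {3-[4-(2-{2-[3-(1,3-dioxolan-2-yl)phenoxy]-3,4-dimethoxyphenyl}ethyl)phenoxy]-4-methoxyphenyl}methanamine | NCc1ccc(OC)c(Oc2ccc(CCc3ccc(OC)c(OC)c3Oc3cccc(c3)C3OCCO3)cc2)c1 | intermediate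
13 | 3-(6-{2-[4-(5-(aminomethyl)-2-methoxyphenoxy)phenyl]ethyl}-2,3-dimethoxyphenoxy)benzaldehyde hydrochloride (not isolated) | Cl.NCc1ccc(OC)c(Oc2ccc(CCc3ccc(OC)c(OC)c3Oc3cccc(C=O)c3)cc2)c1 | intermediate
14 | 19-membered macrocyclic aldimine, ring D–CH=N–CH2–ring A, tri-O-methyl (not isolated; C=N geometry as the ring prefers) | COc1ccc2cc1Oc1ccc(cc1)CCc1ccc(OC)c(OC)c1Oc1cccc(c1)C=NC2 | intermediate
15 | 19-membered aza-macrocycle: marchantin H tri-O-methyl ether with an NH inserted between the ring D CH2 and the ring A CH2 | COc1ccc2cc1Oc1ccc(cc1)CCc1ccc(OC)c(OC)c1Oc1cccc(c1)CNC2 | intermediate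
16 | N-amino adduct: 15 carrying N(OCH2Ph)C(=O)C6H4-4-CF3 on the ring nitrogen (not isolated) | COc1ccc2cc1Oc1ccc(cc1)CCc1ccc(OC)c(OC)c1Oc1cccc(c1)CN(C2)N(OCc1ccccc1)C(=O)c1ccc(cc1)C(F)(F)F | intermediate
17 | isodiazene (1,1-diazene) of 15 (not isolated) | COc1ccc2cc1Oc1ccc(cc1)CCc1ccc(OC)c(OC)c1Oc1cccc(c1)C[N+](=[N-])C2 | intermediate
18 | marchantin H tri-O-methyl ether (18-membered ring) | COc1ccc2cc1Oc1ccc(cc1)CCc1ccc(OC)c(OC)c1Oc1cccc(c1)CC2 | intermediate
19 | marchantin H | Oc1ccc2cc1Oc1ccc(cc1)CCc1ccc(O)c(O)c1Oc1cccc(c1)CC2 | target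

**Count and risks**
Total steps: 10. Longest linear sequence: 8 steps (steps 1, 2, 3, 6, 7, 8, 9, 10).

Most likely to fail:

1. Step 9. The 1,2-hydrogen shift of the isodiazene to a hydrazone, or slow N-amination of the macrocyclic amine, may compete with ring-closing recombination of the radical pair. Fallback (sets out from 11, returns at 18): hydrogenation of 11 (H2, Pd/C, EtOAc, rt) should saturate only the alkene and give the bibenzyl nitrile acetal F1. Reduction with iBu2AlH (CH2Cl2, −78 °C) followed by 1 M HCl should convert nitrile and acetal into the dialdehyde F2. McMurry coupling with low-valent titanium (TiCl4, Zn, pyridine, THF, reflux, slow addition) should close the ring to the macrocyclic stilbene F3. Hydrogenation (H2, Pd/C) then gives 18.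

2. Step 8. Intermolecular imine condensation may lead to oligomers, or the product amine may be alkylated by a second aldehyde. Fallback (sets out from 12, returns at 15): sulfonylation of 12 with 2-nitrobenzenesulfonyl chloride and Et3N should give the nosyl amide acetal F4. Hydrolysis (1 M HCl, THF) gives the nosyl amide aldehyde F5, and NaBH4 gives the nosyl amide benzylic alcohol F6. Mitsunobu macrocyclisation (PPh3, diisopropyl azodicarboxylate, THF/toluene, slow addition) forms the C–N bond irreversibly by N-alkylation and gives the N-nosyl aza-macrocycle F7. Thiophenol and K2CO3 in DMF then remove the sulfonyl group to give 15.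

3. Step 7. The nascent primary amine may condense with the intermediate aldimine to give a secondary amine, or the alkene may be incompletely saturated. Fallback (sets out from 11, returns at 13): reduction of 11 with NiCl2·6H2O and NaBH4 in MeOH in the presence of Boc2O should reduce nitrile and alkene and trap the amine at once as the tert-butyl carbamate acetal F8. 4 M HCl in dioxane/water then removes carbamate and acetal together to give 13, which enters step 8 at the neutralisation stage.

Further compounds
F1 | step 9 | 3-[4-(2-{2-[3-(1,3-dioxolan-2-yl)phenoxy]-3,4-dimethoxyphenyl}ethyl)phenoxy]-4-methoxybenzonitrile | N#Cc1ccc(OC)c(Oc2ccc(CCc3ccc(OC)c(OC)c3Oc3cccc(c3)C3OCCO3)cc2)c1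
F2 | step 9 | 3-(4-{2-[2-(3-formylphenoxy)-3,4-dimethoxyphenyl]ethyl}phenoxy)-4-methoxybenzaldehyde | O=Cc1ccc(OC)c(Oc2ccc(CCc3ccc(OC)c(OC)c3Oc3cccc(C=O)c3)cc2)c1
F3 | step 9 | macrocyclic stilbene: 18 with CH=CH in place of the ring D–CH2–CH2–ring A bridge (E/Z left open) | COc1ccc2cc1Oc1ccc(cc1)CCc1ccc(OC)c(OC)c1Oc1cccc(c1)C=C2
F4 | step 8 | N-{3-[4-(2-{2-[3-(1,3-dioxolan-2-yl)phenoxy]-3,4-dimethoxyphenyl}ethyl)phenoxy]-4-methoxybenzyl}-2-nitrobenzenesulfonamide | O=S(=O)(NCc1ccc(OC)c(Oc2ccc(CCc3ccc(OC)c(OC)c3Oc3cccc(c3)C3OCCO3)cc2)c1)c1ccccc1[N+](=O)[O-]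
F5 | step 8 | N-{3-[4-(2-{2-(3-formylphenoxy)-3,4-dimethoxyphenyl}ethyl)phenoxy]-4-methoxybenzyl}-2-nitrobenzenesulfonamide | O=S(=O)(NCc1ccc(OC)c(Oc2ccc(CCc3ccc(OC)c(OC)c3Oc3cccc(C=O)c3)cc2)c1)c1ccccc1[N+](=O)[O-]
F6 | step 8 | N-{3-[4-(2-{2-[3-(hydroxymethyl)phenoxy]-3,4-dimethoxyphenyl}ethyl)phenoxy]-4-methoxybenzyl}-2-nitrobenzenesulfonamide | O=S(=O)(NCc1ccc(OC)c(Oc2ccc(CCc3ccc(OC)c(OC)c3Oc3cccc(CO)c3)cc2)c1)c1ccccc1[N+](=O)[O-]
F7 | step 8 | N-(2-nitrobenzenesulfonyl) derivative of aza-macrocycle 15 | COc1ccc2cc1Oc1ccc(cc1)CCc1ccc(OC)c(OC)c1Oc1cccc(c1)CN(C2)S(=O)(=O)c1ccccc1[N+](=O)[O-]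
F8 | step 7 | tert-butyl N-{3-[4-(2-{2-[3-(1,3-dioxolan-2-yl)phenoxy]-3,4-dimethoxyphenyl}ethyl)phenoxy]-4-methoxybenzyl}carbamate | CC(C)(C)OC(=O)NCc1ccc(OC)c(Oc2ccc(CCc3ccc(OC)c(OC)c3Oc3cccc(c3)C3OCCO3)cc2)c1
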